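Retrosynthetic overview
1. Target 16 ⇒ 15 by allylic oxidation of the C8 methyl (C17) to the aldehyde, with C7=C8 already in place; the side chain C12–C16 comes from cross-metathesis with methyl acrylate and a catalyst-controlled conjugate methylation (C13).
2. The C9–C11 bond and H9 come from 1,2-addition of a butenyl Grignard reagent to the C9 ketone of bicyclic enone 9, then palladium/formate hydrogenolysis of the tertiary allylic carbonate (hydride to C9, alkene stays at C7=C8).
3. Key disconnection, C3–C4 of ring A: 9 ⇒ monocyclic keto-aldehyde 8. An iron hydride turns the isopropenyl group on C5 into the C4 tertiary radical, which closes onto the C3 aldehyde carried by the chain on C10.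
4. Ring B is not built: it is the ring of (S)-carvone (carbonyl = C9, ring methyl = C17 on C8, C7=C8, isopropenyl on C5), and C10 is made quaternary by two enolate alkylations. Ring order: ring B (chiral pool), then ring A (step 5), the last ring closed.
5. Enabling feature: in ring A the C3 carbinol is bonded to the gem-dimethyl C4, which is bonded to ring-fusion C5, so C3/C4 is an aldehyde + isopropenyl retron, and ring B has the p-menthane pattern (C17 on C8 para to C4 on C5). Closing ring A at C3–C4, not at a fusion bond, lets the trans C5/C10 relation be set beforehand; closure at a fusion atom would be forced towards the cis-decalin.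

Key step: step 5

Numbering: labdane numbering of the target is used for all intermediates (carvone C1, C2, 2-CH3, C3, C4, C5, C6 become C9, C8, C17, C7, C6, C5, C10).
Assumption: in step 9 the Tol-BINAP enantiomer is the one that sends methyl to the Re face of C13 of the (E)-enoate; it is written as (R)-Tol-BINAP, and the mirror-image ligand would be taken if the sense of induction proves opposite.

Step 1
Reactants: 1 (S)-(+)-carvone
Product: 3 6-methylcarvone (methyl mainly trans to isopropenyl; the C6 epimers converge in step 2), via lithium enolate 2 (not isolated)
Conditions: LDA (LiN(i-Pr)2), THF, −78 °C; MeI, −78 → 0 °C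
Reagents that add atoms: iodomethane CI
Why: Kinetic α′-deprotonation of the enone gives the cross-conjugated enolate, which is C-methylated (enolate alkylation); the new centre is planarised again in step 2, so its configuration does not matter.

Step 2
Reactants: 3 6-methylcarvone
Product: 5 6-allyl-6-methylcarvone (allyl trans to isopropenyl), via lithium enolate 4 (not isolated)
Conditions: LDA, THF, −78 → 0 °C; allyl bromide, DMPU, −78 °C → rt
Reagents that add atoms: allyl bromide C=CCBr
Why: Second kinetic enolate alkylation, in which allyl bromide should attack the tetrasubstituted enolate carbon anti to the neighbouring C5 isopropenyl group, setting quaternary C10 with the future C1 chain trans to the future C4 substituent and the methyl cis to it.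

Step 3
Reactants: 5 6-allyl-6-methylcarvone
Product: 7 primary alcohol (3-hydroxypropyl chain on C10), via alkylborane 6 (not isolated)
Conditions: Sia2BH (made from BH3·THF and 2-methylbut-2-ene), THF, 0 °C; then Me3NO·2H2O, 65 °C
Reagents that add atoms: trimethylamine N-oxide C[N+](C)(C)[O-]
Why: Anti-Markovnikov hydroboration–oxidation, in which the bulky dialkylborane should take the monosubstituted allyl alkene far faster than the isopropenyl group, the enone alkene or the hindered conjugated ketone, while amine-oxide oxidation avoids the alkaline peroxide that would epoxidise the enone.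

Step 4
Reactants: 7 primary alcohol
Product: 8 keto-aldehyde (3-oxopropyl chain on C10)
Conditions: Dess–Martin periodinane, CH2Cl2, rt
Reagents that add atoms: none
Why: Dess–Martin oxidation of the primary alcohol should stop at the aldehyde and leave the enone and the isopropenyl group untouched.

Step 5
Reactants: 8 keto-aldehyde
Product: 9 bicyclic hydroxy enone (trans-decalin, 3-OH equatorial)
Conditions: Fe(acac)3 (0.5 equiv), PhSiH3 (2.5 equiv), EtOH, 60 °C, argon, high dilution
Reagents that add atoms: none
Why: An iron hydride formed from Fe(acac)3 and PhSiH3 transfers a hydrogen atom to the CH2 terminus of the isopropenyl group (Markovnikov hydrogen-atom transfer), making C4 a tertiary radical that carries both methyl groups; this radical adds to the aldehyde carbon C3, and the alkoxy radical is reduced by divalent iron and protonated by ethanol. The closest known reaction type is the iron-hydride-initiated reductive radical cyclisation of alkene-tethered ketones, together with the addition of such radicals to aldehydes. Ring A closes in the 6-exo-trig mode onto the C=O group through the C3–C4 bond, which is not a ring-fusion bond, so the trans relation of C5 and C10 from steps 1 and 2 passes unchanged into a trans-decalin. C3 is controlled by the chair transition state on the trans-diequatorial C5/C10 scaffold, with the carbonyl oxygen pseudo-equatorial, which should give the equatorial 3-OH cis to the C10 methyl; C4 becomes the gem-dimethyl quaternary carbon and is not stereogenic. The step needs hydrogen-atom transfer to the electron-rich 1,1-disubstituted alkene rather than to the electron-poor trisubstituted enone alkene, and ring closure faster than simple reduction of the radical or intermolecular Giese addition to an enone. The first is the normal donor-alkene preference of iron hydrides; the second is secured by the quaternary C10 and ring B holding C3 next to C4, by dilution, and by the fact that attack of C4 on the enone of the same molecule would need a four-membered ring.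

Step 6
Reactants: 9 bicyclic hydroxy enone
Product: 11 bis(methyl carbonate) of the C9 adduct, via magnesium dialkoxide 10 (not isolated)
Conditions: but-3-enylmagnesium bromide (3.5 equiv), CeCl3, THF, −78 → 0 °C; then ClCO2Me, DMAP (cat.), −78 °C → rt
Reagents that add atoms: but-3-enylmagnesium bromide C=CCC[Mg]Br; methyl chloroformate COC(=O)Cl
Why: Organocerium-type 1,2-addition to the hindered enone after deprotonation of the 3-OH, in which the nucleophile should enter C9 anti to the axial C10 methyl; acylation of both alkoxides in the same flask gives the tertiary allylic carbonate and a spectator C3 carbonate.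

Step 7
Reactants: 11 bis(methyl carbonate)
Product: 13 C9-butenyl alcohol with C7=C8 and H9 anti to the C10 methyl, via carbonate 12 (not isolated)
Conditions: Pd(OAc)2 (5 mol%), n-Bu3P (5 mol%), HCO2NH4, THF, 45 °C; then MeOH, K2CO3, 40 °C
Reagents that add atoms: none
Why: Palladium-catalysed formate hydrogenolysis of an allylic carbonate (Tsuji type): zerovalent palladium ionises the carbonate anti to the leaving group, and hydride passes from the palladium formate to the more substituted allyl terminus C9 on the metal face, which should leave the C7=C8 alkene and place H9 opposite the C10 methyl (side chain equatorial); methanolysis then removes the C3 carbonate.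

Step 8
Reactants: 13 C9-butenyl alcohol
Product: 14 (E)-enoate
Conditions: methyl acrylate (5 equiv), second-generation Hoveyda–Grubbs catalyst (3 mol%), CH2Cl2, 40 °C
Reagents that add atoms: methyl acrylate C=CC(=O)OC
Why: Olefin cross-metathesis of the terminal alkene with an acrylate should give the (E)-enoate, the trisubstituted ring alkene being inert under these conditions.

Step 9
Reactants: 14 (E)-enoate
Product: 15 methyl ester with the C13 methyl group (17-deoxo target)
Conditions: MeMgBr (3 equiv), CuI (2 mol%), (R)-Tol-BINAP (3 mol%), t-BuOMe, −20 °C
Reagents that add atoms: methylmagnesium bromide C[Mg]Br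
Why: Copper-catalysed enantioselective conjugate addition of a Grignard reagent to an (E)-α,β-unsaturated ester, in which the chiral bisphosphine–copper catalyst sets C13 under reagent control far from the ring stereocentres, the first equivalent of MeMgBr only deprotonating the 3-OH.

Step 10
Reactants: 15 methyl ester (17-deoxo target)
Product: 16 CNP0285000.1 (target)
Conditions: SeO2 (1.5 equiv), 1,4-dioxane, trace H2O, 80 °C
Reagents that add atoms: selenium dioxide O=[Se]=O
Why: Riley allylic oxidation (ene reaction, [2,3]-shift, then oxidation of the allylic alcohol) should take the methyl group on the more substituted alkene carbon C8 to the conjugated aldehyde, because the other allylic site on that carbon, C9–H, is tertiary and shielded by quaternary C10 and the side chain.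

Compound list
1 | (S)-(+)-carvone, (5S)-2-methyl-5-(prop-1-en-2-yl)cyclohex-2-en-1-one | O=C1C(C)=CC[C@H](C(C)=C)C1 | starting material
2 | lithium enolate of 1 (cross-conjugated, C9=C10) | [Li]OC1=C[C@@H](C(C)=C)CC=C1C | intermediate (not isolated)
3 | 6-methylcarvone, (5S,6R)-2,6-dimethyl-5-(prop-1-en-2-yl)cyclohex-2-en-1-one (trans isomer drawn; the 6-epimer is carried along) | O=C1C(C)=CC[C@H](C(C)=C)[C@H]1C | intermediate
4 | lithium enolate of 3 | [Li]OC1=C(C)[C@@H](C(C)=C)CC=C1C | intermediate (not isolated)
5 | (5R,6R)-2,6-dimethyl-6-(prop-2-en-1-yl)-5-(prop-1-en-2-yl)cyclohex-2-en-1-one (allyl trans, methyl cis to isopropenyl) | O=C1C(C)=CC[C@H](C(C)=C)[C@@]1(C)CC=C | intermediate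
6 | B-alkyl disiamylborane from 5 (boron on the terminal carbon of the former allyl group) | O=C1C(C)=CC[C@H](C(C)=C)[C@@]1(C)CCCB(C(C)C(C)C)C(C)C(C)C | intermediate (not isolated)
7 | 6-(3-hydroxypropyl)-2,6-dimethyl-5-(prop-1-en-2-yl)cyclohex-2-en-1-one (configuration as in 5) | O=C1C(C)=CC[C@H](C(C)=C)[C@@]1(C)CCCO | intermediate
8 | 3-[1,3-dimethyl-2-oxo-6-(prop-1-en-2-yl)cyclohex-3-en-1-yl]propanal (configuration as in 5) | O=C1C(C)=CC[C@H](C(C)=C)[C@@]1(C)CCC=O | intermediate
9 | 6-hydroxy-2,5,5,8a-tetramethyl-4a,5,6,7,8,8a-hexahydronaphthalen-1(4H)-one (trans-fused; OH equatorial, cis to the angular methyl; labdane 3-hydroxy-7-en-9-one) | O=C1C(C)=CC[C@@H]2C(C)(C)[C@H](O)CC[C@@]12C | intermediate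
10 | bis(bromomagnesium) dialkoxide of the 9-(but-3-enyl)-3,9-diol (butenyl anti to the C10 methyl) | C=CCC[C@@]1(O[Mg]Br)C(C)=CC[C@@H]2C(C)(C)[C@H](O[Mg]Br)CC[C@@]12C | intermediate (not isolated)
11 | 3,9-bis(methoxycarbonyloxy) derivative of the 9-(but-3-enyl) diol | C=CCC[C@@]1(OC(=O)OC)C(C)=CC[C@@H]2C(C)(C)[C@H](OC(=O)OC)CC[C@@]12C | intermediate
12 | C3 methyl carbonate of 13 | C=CCC[C@@H]1C(C)=CC[C@@H]2C(C)(C)[C@H](OC(=O)OC)CC[C@@]12C | intermediate (not isolated)
13 | 5-(but-3-en-1-yl)-1,1,4a,6-tetramethyl-1,2,3,4,4a,5,8,8a-octahydronaphthalen-2-ol (trans-fused; H9 anti, butenyl cis to the C10 methyl) | C=CCC[C@@H]1C(C)=CC[C@@H]2C(C)(C)[C@H](O)CC[C@@]12C | intermediate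
14 | methyl (E)-enoate from 13 (C13=C14, ester at C15) | COC(=O)/C=C/CC[C@@H]1C(C)=CC[C@@H]2C(C)(C)[C@H](O)CC[C@@]12C | intermediate
15 | methyl (3R,13R)-3-hydroxy-ent-labd-7-en-15-oate | COC(=O)C[C@H](C)CC[C@@H]1C(C)=CC[C@@H]2C(C)(C)[C@H](O)CC[C@@]12C | intermediate
16 | CNP0285000.1, methyl (3R,13R)-3-hydroxy-17-oxo-ent-labd-7-en-15-oate | COC(=O)C[C@H](C)CC[C@@H]1C(C=O)=CC[C@@H]2C(C)(C)[C@H](O)CC[C@@]12C | target

Total step count: 10. Longest linear sequence: 10 steps from (S)-carvone; the route is fully linear and every other input is a commercial reagent.

Steps most likely to fail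

Step 5. What may go wrong: the cyclised alkoxy radical may fragment back to the tertiary radical faster than it is reduced, so that the isopropenyl group is merely hydrogenated, and facial control at C3 may be incomplete. The fallback sets out from 8 and returns at 9. The aldehyde is converted with I2 and aqueous NH3 in THF into keto nitrile F1. The same iron-hydride hydrogen-atom transfer (Fe(acac)3, PhSiH3, EtOH) then triggers the known radical cyclisation onto a nitrile, which does not revert, and hydrolysis on work-up gives diketone F2. NaBH4 (MeOH/CH2Cl2, −40 °C) should reduce the saturated C3 ketone in preference to the hindered conjugated C9 ketone, with axial hydride attack giving the equatorial alcohol 9.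

Step 7. What may go wrong: hydride may be delivered to the less hindered terminus C7 (tetrasubstituted C8=C9 alkene), the allylpalladium species may undergo β-hydride elimination to dienes, or the C9 configuration may be lost by facial exchange of the allyl complex. The fallback sets out from 11 and returns at 13. Pd(PPh3)4 with Bu4NOAc in THF moves the oxygen to the less hindered terminus with net retention of face and gives allylic acetate F3 (7-OAc cis to the C10 methyl, C8=C9). K2CO3 in MeOH gives diol F4. A Myers reductive transposition (2-nitrobenzenesulfonylhydrazide, PPh3, DEAD, THF, −30 °C → rt) then substitutes the allylic C7 hydroxyl with inversion, the neopentyl C3 hydroxyl staying inert. Loss of N2 with a sigmatropic hydrogen shift places hydrogen on C9 from that face and moves the alkene to C7=C8, which is 13.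

Step 10. What may go wrong: oxidation may occur at the other allylic positions (C6, C9), the enal may be over-oxidised at C9, or acid may move the alkene into the C8=C9 position. The fallback sets out from 15 and returns at 16. mCPBA (CH2Cl2, 0 °C) epoxidises C7=C8 from the face opposite the C10 methyl to epoxide F5. Et2Al(TMP) (diethylaluminium 2,2,6,6-tetramethylpiperidide, toluene, 0 °C) removes a C17 proton and opens the epoxide to the exocyclic allylic alcohol F6. Ph3SiOReO3 (cat., Et2O) effects the 1,3-transposition to the primary allylic alcohol F7 with the trisubstituted C7=C8 alkene. MnO2 (CH2Cl2) oxidises only this allylic alcohol, giving 16.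

Further compounds
F1 | step 5 | keto nitrile, 3-[1,3-dimethyl-2-oxo-6-(prop-1-en-2-yl)cyclohex-3-en-1-yl]propanenitrile | O=C1C(C)=CC[C@H](C(C)=C)[C@@]1(C)CCC#N
F2 | step 5 | diketone, 3-oxo analogue of 9 | O=C1C(C)=CC[C@@H]2C(C)(C)C(=O)CC[C@@]12C
F3 | step 7 | allylic acetate (7-OAc, C8=C9, C3 methyl carbonate) | C=CCCC1=C(C)[C@H](OC(C)=O)C[C@@H]2C(C)(C)[C@H](OC(=O)OC)CC[C@@]12C
F4 | step 7 | 3,7-diol with C8=C9 | C=CCCC1=C(C)[C@H](O)C[C@@H]2C(C)(C)[C@H](O)CC[C@@]12C
F5 | step 10 | 7,8-epoxide of 15 (oxygen anti to the C10 methyl) | COC(=O)C[C@H](C)CC[C@@H]1[C@@]2(C)O[C@H]2C[C@@H]3C(C)(C)[C@H](O)CC[C@@]13C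
F6 | step 10 | exocyclic allylic alcohol (C8=C17, 7-OH) | COC(=O)C[C@H](C)CC[C@@H]1C(=C)[C@@H](O)C[C@@H]2C(C)(C)[C@H](O)CC[C@@]12C
F7 | step 10 | primary allylic alcohol (17-OH, C7=C8) | COC(=O)C[C@H](C)CC[C@@H]1C(CO)=CC[C@@H]2C(C)(C)[C@H](O)CC[C@@]12C
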